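## Retrosynthetic overview

1. Target 24 ⇐ diol 22 ⇐ 21. The strategy rests on the cyclobutane C4–C5–C11–C10: its quaternary C10 lies next to oxygenated C9, and its C4 is the γ-carbon of the ring A enone (C1=O, C2=C3).
2. Key disconnection C4–C10: 21 ⇐ cis-fused bicycle 20, which carries an upper-face 9,10-epoxide and a C1 silyl dienol ether (C1=C2–C3=C4). A Lewis acid opens C10–O and C4 closes the four-membered ring.
3. 20 ⇐ enone 18 ⇐ cycloadduct 9: ring A by Diels–Alder addition of silyloxydiene 8 across C5=C11 of cycloheptenone 6 (bonds C4–C5 and C1–C11).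
4. 6 ⇐ ring B by ring-closing metathesis (C5=C11) and allylic oxidation of the tert-prenylation product of hex-5-enal. The C7 carbinol is a relay centre: it steers the cycloaddition and is then inverted by oxidation–reduction.
5. Ring order: B (seven-membered), then A (six-membered), then the four-membered ring.

Key step: step 17

## Conventions and assumptions

- Numbering: longipinane numbering is used for all bicyclic and tricyclic compounds. Ring A = C1, C2, C3, C4, C5, C11; ring B = C5, C6, C7, C8, C9, C10, C11; four-membered ring = C4, C5, C11, C10. In monocycles 5 and 6 the same atom labels are used (ketone carbon of 6 = C10, alkene = C11=C5, CMe2 = C6, carbinol = C7).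
- Faces: the "upper face" of ring B carries H5 and H11; the "lower face" carries C1 and C4. The target has 7-O on the lower face, and 9-O and the C10 methyl on the upper face.
- Assumption (step 1): (S)-SEGPHOS is taken to give the (4S)-carbinol 3; if the sense is the reverse, the (R)-ligand is used.
- Assumption (step 6): the diene is expected to add anti to the C7 silyloxy group. C7 is therefore made with the configuration opposite to that of the target and is inverted in steps 10 and 11. If the cycloaddition preferred the syn face, the other ligand antipode would be used and steps 10 and 11 dropped.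

## Route

Step 1
Reactants: 1 hex-5-enal; 2 3-methylbuta-1,2-diene
Product: 3 (4S)-3,3-dimethylnona-1,8-dien-4-ol
Conditions: [Ir(cod)Cl]2 (2.5 mol %), (S)-SEGPHOS (5 mol %), 4-cyano-3-nitrobenzoic acid (10 mol %), Cs2CO3 (20 mol %), i-PrOH (2 equiv), THF, 60 °C
Reagents that add atoms: none
Why: Iridium-catalysed transfer-hydrogenative reverse prenylation (tert-prenylation) of aliphatic aldehydes with 1,1-dimethylallene is established and sets the C7 carbinol under catalyst control through a closed allyliridium transition state; the (S) configuration is chosen because this centre is a relay for step 6 and is corrected in steps 10 and 11.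

Step 2
Reactants: 3 (4S)-3,3-dimethylnona-1,8-dien-4-ol
Product: 4 triethylsilyl ether of 3
Conditions: TESOTf, 2,6-lutidine, CH2Cl2, −78 to 0 °C
Reagents that add atoms: triethylsilyl trifluoromethanesulfonate, CC[Si](CC)(CC)OS(=O)(=O)C(F)(F)F
Why: Silyl triflate silylation is reliable for hindered neopentyl-type secondary alcohols and does not touch the stereocentre.

Step 3
Reactants: 4 triethylsilyl ether of 3
Product: 5 triethyl{[(1S)-2,2-dimethylcyclohept-3-en-1-yl]oxy}silane
Conditions: second-generation Grubbs catalyst (H2IMes)(PCy3)Cl2Ru=CHPh (3 mol %), CH2Cl2 (0.01 M), 40 °C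
Reagents that add atoms: none
Why: Ring-closing metathesis of a 1,8-diene to a cycloheptene is routine with this catalyst; the vinyl group next to the quaternary carbon reacts only in the intramolecular step, so ring B closes at C5=C11 without any change at C7.

Step 4
Reactants: 5 triethyl{[(1S)-2,2-dimethylcyclohept-3-en-1-yl]oxy}silane
Product: 6 (5S)-4,4-dimethyl-5-(triethylsilyloxy)cyclohept-2-en-1-one
Conditions: Rh2(cap)4 (cap = caprolactamate, 1 mol %), t-BuOOH (5 equiv), K2CO3, CH2Cl2, 23 °C
Reagents that add atoms: tert-butyl hydroperoxide, CC(C)(C)OO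
Why: Dirhodium caprolactamate/hydroperoxide allylic oxidation turns cycloalkenes into enones; here only C10 carries allylic hydrogens (C6 is quaternary) and the unhindered C10 end of the allyl radical is oxygenated, so the C10 enone forms with C7 untouched.

Step 5
Reactants: 7 3-methylbut-2-enal
Product: 8 tert-butyl(dimethyl){[(1E)-3-methylbuta-1,3-dien-1-yl]oxy}silane
Conditions: TBSOTf, Et3N, Et2O, 0 to 23 °C
Reagents that add atoms: tert-butyldimethylsilyl trifluoromethanesulfonate, CC(C)(C)[Si](C)(C)OS(=O)(=O)C(F)(F)F
Why: Soft enolisation (O-silylation of the enal, then γ-deprotonation by the amine) is the standard way to 1-silyloxy-3-methylbuta-1,3-dienes and gives the (E)-dienol ether.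

Step 6
Reactants: 6 (5S)-4,4-dimethyl-5-(triethylsilyloxy)cyclohept-2-en-1-one; 8 tert-butyl(dimethyl){[(1E)-3-methylbuta-1,3-dien-1-yl]oxy}silane
Product: 9 cis-fused cycloadduct (C10 ketone; C2=C3; 1-OTBS; 7-OTES on the upper face)
Conditions: 8 (2 equiv), Me2AlCl (1.1 equiv), CH2Cl2, −78 to −20 °C
Reagents that add atoms: none
Why: Lewis-acid-promoted Diels–Alder reaction of a cycloalk-2-enone with a 1-silyloxydiene: the oxygen and methyl substituents both raise the coefficient at the diene CH2 terminus, so C4 bonds to the β-carbon C5 and C1 to C11; suprafacial addition to the cis-enone sets H5 and H11 cis; the diene takes the axial trajectory on the ring B face trans to the equatorial C7 silyloxy group (the sense seen in additions to 5-substituted cycloalkenones), which places ring A on the lower face; and the endo transition state puts the C1 silyloxy group cis to C10, a centre that is erased in step 13.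

Step 7
Reactants: 9 cis-fused cycloadduct
Product: 11 C10 enol triflate (C9=C10), via potassium enolate 10 (not isolated)
Conditions: KN(SiMe3)2 (1.05 equiv), THF, −78 °C; then PhNTf2, −78 to 0 °C
Reagents that add atoms: N-phenylbis(trifluoromethanesulfonimide), O=S(=O)(N(c1ccccc1)S(=O)(=O)C(F)(F)F)C(F)(F)F
Why: Kinetic deprotonation with a hindered amide base removes a C9 methylene proton rather than the tertiary, shielded H11, and O-triflation of the enolate (enol triflate formation) fixes the C9=C10 position while leaving C11 and the β-silyloxy group at C1 intact.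

Step 8
Reactants: 11 C10 enol triflate
Product: 12 C10-methyl diene (C9=C10 and C2=C3; 1-OTBS; 7-OTES)
Conditions: MeMgBr (1.5 equiv), Fe(acac)3 (5 mol %), THF/NMP, −30 to 0 °C
Reagents that add atoms: methylmagnesium bromide, C[Mg]Br
Why: Iron-catalysed Kumada-type coupling of alkenyl triflates with methyl Grignard reagent is fast at low temperature, tolerates silyl ethers and replaces the triflate by the C10 methyl group without moving the alkene.

Step 9
Reactants: 12 C10-methyl diene
Product: 13 7-epi alcohol (7-OH on the upper face; 1-OTBS kept)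
Conditions: HF·pyridine, pyridine, THF, 0 °C
Reagents that add atoms: none
Why: Fluoride cleaves a triethylsilyl ether much faster than a secondary tert-butyldimethylsilyl ether, so buffered HF·pyridine frees only the C7 hydroxyl (selective silyl ether cleavage).

Step 10
Reactants: 13 7-epi alcohol
Product: 14 C7 ketone
Conditions: Dess–Martin periodinane, NaHCO3, CH2Cl2, 0 to 23 °C
Reagents that add atoms: none
Why: Buffered Dess–Martin oxidation converts the hindered secondary alcohol into the ketone under neutral conditions that do not move the β,γ-alkene C9=C10 into conjugation.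

Step 11
Reactants: 14 C7 ketone
Product: 15 7-alcohol with the target configuration (7-OH on the lower face)
Conditions: NaBH4, MeOH, −20 °C
Reagents that add atoms: none
Why: Borohydride reduction: hydride should reach C7 from the upper face past H5 (axial attack on the chair-like ring B in which the C5–C4 bond is equatorial, the lower face being screened by ring A), giving the equatorial lower-face alcohol cis to C4, which is also the more stable epimer and has the C7 configuration of the target.

Step 12
Reactants: 15 7-alcohol with the target configuration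
Product: 16 1,7-diol
Conditions: n-Bu4NF, THF, 23 °C
Reagents that add atoms: none
Why: Fluoride desilylation removes the allylic silyl ether at C1 without affecting any stereocentre.

Step 13
Reactants: 16 1,7-diol
Product: 17 7-hydroxy enone (C1=O, C2=C3)
Conditions: activated MnO2 (excess), CH2Cl2, 23 °C
Reagents that add atoms: none
Why: MnO2 oxidises allylic alcohols selectively, so only C1 becomes a ketone while the saturated C7 carbinol is kept, and the neutral conditions avoid enolisation at the doubly activated C11.

Step 14
Reactants: 17 7-hydroxy enone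
Product: 18 7-silyloxy enone (7-OTBS; C9=C10)
Conditions: TBSOTf, 2,6-lutidine, CH2Cl2, −78 °C
Reagents that add atoms: tert-butyldimethylsilyl trifluoromethanesulfonate, CC(C)(C)[Si](C)(C)OS(=O)(=O)C(F)(F)F
Why: Silyl triflate with a weak hindered base silylates the neopentyl-type alcohol at low temperature without enolising the enone, and the lower-face silyl ether also blocks hydroxyl direction in the next step.

Step 15
Reactants: 18 7-silyloxy enone
Product: 19 upper-face 9,10-epoxy enone
Conditions: mCPBA, NaHCO3, CH2Cl2, 0 °C
Reagents that add atoms: 3-chloroperoxybenzoic acid, OOC(=O)c1cccc(Cl)c1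
Why: Prilezhaev epoxidation: the peracid selects the electron-rich trisubstituted C9=C10 over the enone alkene and attacks the upper face, anti to the pseudo-axial C11–C1 bond (held axial to avoid strain with the C10 methyl group) and anti to the lower-face C7 silyloxy group, which sets C9 and C10 with oxygen on the upper face.

Step 16
Reactants: 19 upper-face 9,10-epoxy enone
Product: 20 epoxy silyl dienol ether (C1(OTBS)=C2–C3=C4)
Conditions: TBSOTf (1.3 equiv), Et3N (3 equiv), CH2Cl2, −78 to −20 °C
Reagents that add atoms: tert-butyldimethylsilyl trifluoromethanesulfonate, CC(C)(C)[Si](C)(C)OS(=O)(=O)C(F)(F)F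
Why: Soft enolisation of a cyclohexenone with silyl triflate and amine is a known way to the linear silyl dienol ether: the amine removes the exposed γ-proton at C4 of the O-silylated enone (endocyclic C3=C4 being the thermodynamic isomer), H11 lies near the carbonyl plane and is shielded by quaternary C10, and no free enolate is present to trigger β-elimination of the epoxide.

Step 17
Reactants: 20 epoxy silyl dienol ether
Product: 21 9-hydroxy-7-(tert-butyldimethylsilyloxy)longipin-2-en-1-one
Conditions: MeAlCl2 (1.5 equiv), CH2Cl2, −78 °C; then aq. NaHCO3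
Reagents that add atoms: none
Why: Proposed new method: MeAlCl2 binds the epoxide oxygen and lengthens the tertiary C10–O bond, and the γ-carbon C4 of the silyl dienol ether, held about 3 Å below C10 because the cis ring fusion places C10 axial on ring A, attacks C10 from the side opposite the departing oxygen; loss of the silyl group from the resulting oxocarbenium ion then gives the C1 enone and the C9 aluminium alkoxide, so the closure cannot reverse. The closest known reactions are Lewis-acid epoxide-initiated cation–olefin cyclisations terminated by silyl enol ethers and vinylogous Mukaiyama alkylations with tertiary electrophiles, neither of which has been used to close a four-membered ring. The ring C4–C5–C11–C10 closes in the 4-exo-tet mode, the breaking C10–O bond lying outside the new ring. C10 is set by inversion (attack anti to the upper-face epoxide turns its methyl group to the upper face), C4 is set by the bridge itself because C10 can reach only the ring A face that carries it, and C9 keeps its configuration because its C–O bond is not broken. The step needs γ attack (C4) to beat α attack (C2), 1,2-hydride shift from C9 and proton loss: α attack would place the sp2 carbon C1 inside a four-membered ring and give an unconjugated ketone, whereas the anti alignment of the C4 lobe with the C10–O bond and the conjugated enone product favour closure at C4. Any product silylated at O9 converges in step 18.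

Step 18
Reactants: 21 9-hydroxy-7-(tert-butyldimethylsilyloxy)longipin-2-en-1-one
Product: 22 7,9-dihydroxylongipin-2-en-1-one
Conditions: n-Bu4NF, THF, 23 to 40 °C
Reagents that add atoms: none
Why: Fluoride desilylation frees the C7 hydroxyl; neither carbinol has a retro-aldol path to the enone, so the stereocentres are kept.

Step 19
Reactants: 22 7,9-dihydroxylongipin-2-en-1-one; 23 3-methylbut-2-enoyl chloride
Product: 24 7,9-bis(3-methylbut-2-enoyloxy)longipin-2-en-1-one (target)
Conditions: 23 (3 equiv), pyridine, DMAP (cat.), CH2Cl2, 0 to 23 °C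
Reagents that add atoms: none
Why: DMAP-catalysed acyl transfer (Steglich-type acylation) esterifies both hindered secondary alcohols, and the weak base limits deconjugation of the acid chloride; no stereocentre is touched.

## Compound list

1 | hex-5-enal | C=CCCCC=O | starting material
2 | 3-methylbuta-1,2-diene | CC(C)=C=C | starting material
3 | (4S)-3,3-dimethylnona-1,8-dien-4-ol | C=CCCC[C@H](O)C(C)(C)C=C | intermediate
4 | triethyl{[(4S)-3,3-dimethylnona-1,8-dien-4-yl]oxy}silane | C=CCCC[C@H](O[Si](CC)(CC)CC)C(C)(C)C=C | intermediate
5 | triethyl{[(1S)-2,2-dimethylcyclohept-3-en-1-yl]oxy}silane | CC[Si](CC)(CC)O[C@H]1CCCC=CC1(C)C | intermediate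
6 | (5S)-4,4-dimethyl-5-(triethylsilyloxy)cyclohept-2-en-1-one | CC[Si](CC)(CC)O[C@H]1CCC(=O)C=CC1(C)C | intermediate
7 | 3-methylbut-2-enal | CC(C)=CC=O | starting material
8 | tert-butyl(dimethyl){[(1E)-3-methylbuta-1,3-dien-1-yl]oxy}silane | C=C(C)/C=C/O[Si](C)(C)C(C)(C)C | intermediate
9 | cis-fused cycloadduct: ring B ketone at C10, 6,6-dimethyl, 7-OTES on the upper face; ring A with C2=C3 (3-methyl) and 1-OTBS cis to C10; H5 and H11 on the upper face | CC[Si](CC)(CC)O[C@H]1CCC(=O)[C@@H]2[C@H](O[Si](C)(C)C(C)(C)C)C=C(C)C[C@@H]2C1(C)C | intermediate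
10 | potassium C9=C10 enolate of 9 | CC[Si](CC)(CC)O[C@H]1CC=C([O-])[C@@H]2[C@H](O[Si](C)(C)C(C)(C)C)C=C(C)C[C@@H]2C1(C)C.[K+] | intermediate (not isolated)
11 | C10 enol triflate of 9 (C9=C10) | CC[Si](CC)(CC)O[C@H]1CC=C(OS(=O)(=O)C(F)(F)F)[C@@H]2[C@H](O[Si](C)(C)C(C)(C)C)C=C(C)C[C@@H]2C1(C)C | intermediate
12 | cis-fused 3,6,6,10-tetramethyl 2,9-diene with 1-OTBS and 7-OTES (upper face) | CC[Si](CC)(CC)O[C@H]1CC=C(C)[C@@H]2[C@H](O[Si](C)(C)C(C)(C)C)C=C(C)C[C@@H]2C1(C)C | intermediate
13 | 7-epi alcohol: as 12 with free 7-OH on the upper face | O[C@H]1CC=C(C)[C@@H]2[C@H](O[Si](C)(C)C(C)(C)C)C=C(C)C[C@@H]2C1(C)C | intermediate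
14 | C7 ketone: as 13 with C7=O | O=C1CC=C(C)[C@@H]2[C@H](O[Si](C)(C)C(C)(C)C)C=C(C)C[C@@H]2C1(C)C | intermediate
15 | 7-alcohol with 7-OH on the lower face, 1-OTBS | O[C@@H]1CC=C(C)[C@@H]2[C@H](O[Si](C)(C)C(C)(C)C)C=C(C)C[C@@H]2C1(C)C | intermediate
16 | 1,7-diol (7-OH lower face; 2,9-diene) | O[C@@H]1CC=C(C)[C@@H]2[C@H](O)C=C(C)C[C@@H]2C1(C)C | intermediate
17 | cis-fused 7-hydroxy-3,6,6,10-tetramethyl 2,9-dien-1-one (7-OH lower face) | O[C@@H]1CC=C(C)[C@@H]2C(=O)C=C(C)C[C@@H]2C1(C)C | intermediate
18 | 7-(tert-butyldimethylsilyloxy) 2,9-dien-1-one | CC(C)(C)[Si](C)(C)O[C@@H]1CC=C(C)[C@@H]2C(=O)C=C(C)C[C@@H]2C1(C)C | intermediate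
19 | 9,10-epoxy-7-(tert-butyldimethylsilyloxy) 2-en-1-one, epoxide on the upper face | CC(C)(C)[Si](C)(C)O[C@@H]1C[C@H]2O[C@@]2(C)[C@@H]3C(=O)C=C(C)C[C@@H]3C1(C)C | intermediate
20 | cis-fused 9,10-epoxide (upper face) with 7-OTBS and the C1 silyl dienol ether C1(OTBS)=C2–C3=C4 | CC(C)(C)[Si](C)(C)O[C@@H]1C[C@H]2O[C@@]2(C)[C@@H]3C(O[Si](C)(C)C(C)(C)C)=CC(C)=C[C@@H]3C1(C)C | intermediate
21 | 9-hydroxy-7-(tert-butyldimethylsilyloxy)longipin-2-en-1-one (9-OH and 10-Me upper face, 7-O lower face) | CC(C)(C)[Si](C)(C)O[C@@H]1C[C@@H](O)[C@@]2(C)[C@@H]3C(=O)C=C(C)[C@H]2[C@@H]3C1(C)C | intermediate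
22 | 7,9-dihydroxylongipin-2-en-1-one | O[C@@H]1C[C@@H](O)[C@@]2(C)[C@@H]3C(=O)C=C(C)[C@H]2[C@@H]3C1(C)C | intermediate
23 | 3-methylbut-2-enoyl chloride | CC(C)=CC(=O)Cl | starting material
24 | 7,9-bis(3-methylbut-2-enoyloxy)longipin-2-en-1-one (CNP0105062.1) | CC(C)=CC(=O)O[C@@H]1C[C@@H](OC(=O)C=C(C)C)[C@@]2(C)[C@@H]3C(=O)C=C(C)[C@H]2[C@@H]3C1(C)C | target

## Step count and risks

Total: 19 steps. Longest linear sequence: 18 steps (steps 1–4 and 6–19); step 5 makes the diene in a side branch.

Steps most likely to fail:

1. Step 17 (proposed new method). The opened epoxide may collapse by 1,2-hydride shift from C9 or by proton loss before C4 closes the strained ring, or the dienol ether may simply be desilylated. The fallback uses known chemistry and reverses the polarity of the same bond; it sets out from 20 and returns at 22. N-Bromosuccinimide (THF, −78 °C) brominates the γ-carbon of 20 and should give the 4-bromo epoxy enone F1, with bromine on the ring A face away from C10. BF3·OEt2 then rearranges the epoxide by hydride shift (Meinwald rearrangement) to the 4-bromo-1,9-dione F2. KOt-Bu in t-BuOH/THF forms the more substituted C10 enolate, which displaces the C4 bromide from the rear (intramolecular enolate alkylation, the long-established way to the four-membered ring of bicyclo[3.1.1]heptanes) to give the longipin-2-ene-1,9-dione F3. HF·pyridine frees the C7 hydroxyl to give the 7-hydroxy-1,9-dione F4. Me4NBH(OAc)3 (MeCN/AcOH, −20 °C) then delivers hydride to C9 from the lower-face C7 alkoxyborohydride (hydroxyl-directed 1,3-anti reduction), which should give 22 and leave the enone alone.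

2. Step 6. Cycloaddition at the neopentyl β-carbon C5 may be slow enough for Lewis-acid decomposition of the diene or open-chain Michael addition to take over, and facial discrimination by the C7 silyloxy group may be poor. The fallback makes the two bonds in separate operations; it sets out from 6 and 8 and returns at 9. A vinylogous Mukaiyama–Michael addition (catalytic TBSOTf, CH2Cl2, −78 °C) joins C4 to C5 and should give the silyl enol ether enal F5, whose enol ether is regiodefined toward C11. After E/Z equilibration of the β-methyl enal, BF3·OEt2 closes C11 onto the aldehyde carbon C1 (intramolecular Mukaiyama aldol; the short unsaturated tether favours the cis ring fusion) to give the hydroxy ketone F6. TBSOTf/2,6-lutidine then silylates the C1 hydroxyl to give 9 or its C1 epimer, which converges at 17.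

3. Step 16. The silyl triflate may open the tertiary epoxide, or enolisation may go toward C11 and destroy the epoxide. The fallback reaches the dienol ether by deconjugation and kinetic enolisation; it sets out from 19 and returns at 20. Pyrrolidine (benzene, molecular sieves) should give the linear dienamine F7. Buffered hydrolysis (aq. AcOH/NaOAc, 0 °C) protonates C2 and releases the β,γ-unsaturated ketone F8 (C3=C4). KN(SiMe3)2 with TBSCl at −78 °C then removes one of the doubly activated C2 protons, far more acidic than H11, and O-silylation gives 20.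

Further compounds
F1 | step 17 | 4-bromo-9,10-epoxy-7-(tert-butyldimethylsilyloxy) 2-en-1-one (γ-bromo epoxy enone) | CC(C)(C)[Si](C)(C)O[C@@H]1C[C@H]2O[C@@]2(C)[C@@H]3C(=O)C=C(C)[C@@H](Br)[C@@H]3C1(C)C
F2 | step 17 | 4-bromo-7-(tert-butyldimethylsilyloxy) 2-ene-1,9-dione (C10–H) | CC(C)(C)[Si](C)(C)O[C@@H]1CC(=O)[C@@H](C)[C@@H]2C(=O)C=C(C)[C@@H](Br)[C@@H]2C1(C)C
F3 | step 17 | 7-(tert-butyldimethylsilyloxy)longipin-2-ene-1,9-dione | CC(C)(C)[Si](C)(C)O[C@@H]1CC(=O)[C@@]2(C)[C@@H]3C(=O)C=C(C)[C@H]2[C@@H]3C1(C)C
F4 | step 17 | 7-hydroxylongipin-2-ene-1,9-dione | O[C@@H]1CC(=O)[C@@]2(C)[C@@H]3C(=O)C=C(C)[C@H]2[C@@H]3C1(C)C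
F5 | step 6 | silyl enol ether enal: C10(OTBS)=C11, 7-OTES, C5 bearing the (E)-2-methyl-4-oxobut-2-enyl chain | CC[Si](CC)(CC)O[C@H]1CCC(O[Si](C)(C)C(C)(C)C)=C[C@H](C/C(C)=C/C=O)C1(C)C
F6 | step 6 | cis-fused 1-hydroxy ketone (as 9 with free 1-OH) | CC[Si](CC)(CC)O[C@H]1CCC(=O)[C@@H]2[C@H](O)C=C(C)C[C@@H]2C1(C)C
F7 | step 16 | linear pyrrolidine dienamine of 19 (C1(N)=C2–C3=C4) | CC(C)(C)[Si](C)(C)O[C@@H]1C[C@H]2O[C@@]2(C)[C@@H]3C(N4CCCC4)=CC(C)=C[C@@H]3C1(C)C
F8 | step 16 | β,γ-unsaturated epoxy ketone (C1=O, C3=C4) | CC(C)(C)[Si](C)(C)O[C@@H]1C[C@H]2O[C@@]2(C)[C@@H]3C(=O)CC(C)=C[C@@H]3C1(C)C
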